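**Retrosynthetic overview**

1. The target is traced back, by desilylation and diacetylation, to a diol. The diol comes from hydride reduction of an all-trans 3-formyl-4-(4-methoxybenzoyl)tetrahydrofuran (C7' set by Felkin–Anh addition), and the aroyl group is unmasked by ozonolysis of a β-aryl acrylate.
2. Key disconnection: the tetrahydrofuran ring (O1, C2–C5) comes from ring contraction of a seven-membered cyclic vinyl acetal (a 4,5-dihydro-1,3-dioxepine). The C2–O bond to the enol oxygen is cleaved and the C2–C3 bond is formed, which sets C2 and C3 against C4.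
3. Enabling feature: ring oxygen O1 (on C5) and the oxygen of the C3 acetoxymethyl group are 1,4-related through C5–C4–C3–C9, and C2 is a benzylic, aldehyde-level carbon with a para-oxygenated aryl group. O1, C2 and the C9 oxygen can therefore be tied into a benzylidene acetal whose enol-ether arm (C3=C9–O) later attacks C2.
4. The vinyl acetal comes from an enantioselective Heck reaction between the cis-butenediol acetal of 4-silyloxybenzaldehyde and the enol triflate of methyl 4-methoxybenzoylacetate; this sets C4.
5. Ring order: the seven-membered dioxepine first (acetalisation), then the tetrahydrofuran by contraction. No other ring is built.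

Key step: step 4

Numbering used in the text: tetrahydrofuran O1, C2 (aryl), C3, C4, C5; C9 is the carbon of the C3 side chain and C7' the carbinol carbon on C4.
The enantiomer of BINAP is chosen so that the (5S) Heck product is formed.

**Route**

Step 1
Reactants: 1 (Z)-but-2-ene-1,4-diol; 2 4-(tert-butyldimethylsilyloxy)benzaldehyde
Product: 3 2-[4-(tert-butyldimethylsilyloxy)phenyl]-4,7-dihydro-1,3-dioxepine
Conditions: pyridinium p-toluenesulfonate (cat.), benzene, reflux, Dean–Stark trap
Reagents that add atoms: none
Why: Acid-catalysed acetalisation of the cis-1,4-diol with azeotropic removal of water should close the seven-membered ring while the aryl silyl ether tolerates the weak acid; 3 is achiral, so no stereocentre is set.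

Step 2
Reactants: 4 methyl 3-(4-methoxyphenyl)-3-oxopropanoate
Product: 6 methyl (Z)-3-(4-methoxyphenyl)-3-(trifluoromethanesulfonyloxy)prop-2-enoate, via sodium enolate 5 (not isolated)
Conditions: NaH, Et2O, 0 °C; then Tf2O, −78 → 0 °C
Reagents that add atoms: trifluoromethanesulfonic anhydride, O=S(=O)(OS(=O)(=O)C(F)(F)F)C(F)(F)F
Why: O-sulfonylation of the chelated sodium enolate of a β-keto ester (enol triflate formation) should give the (Z)-triflate, whose geometry is of no consequence because this double bond is cleaved in step 5.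

Step 3
Reactants: 3 2-[4-(tert-butyldimethylsilyloxy)phenyl]-4,7-dihydro-1,3-dioxepine; 6 methyl (Z)-3-(4-methoxyphenyl)-3-(trifluoromethanesulfonyloxy)prop-2-enoate
Product: 7 methyl (E)-3-[(5S)-2-[4-(tert-butyldimethylsilyloxy)phenyl]-4,5-dihydro-1,3-dioxepin-5-yl]-3-(4-methoxyphenyl)prop-2-enoate (both epimers at the acetal carbon)
Conditions: Pd(OAc)2 (5 mol %), BINAP (10 mol %; the antipode that furnishes (5S)-7), iPr2NEt (2 equiv), 3 (3 equiv), benzene, 3 Å molecular sieves, 60 °C
Reagents that add atoms: none
Why: In this asymmetric intermolecular Heck reaction the cationic alkenylpalladium–BINAP species should add syn to one enantiotopic alkene carbon of achiral 3 and so set C5 under ligand control, and because H5 is then anti to palladium, syn β-hydride elimination can only use H7 and leaves the double bond as the enol ether, with the acetal-carbon epimers being irrelevant since that centre is erased in step 4.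

Step 4
Reactants: 7 methyl (E)-3-[(5S)-2-[4-(tert-butyldimethylsilyloxy)phenyl]-4,5-dihydro-1,3-dioxepin-5-yl]-3-(4-methoxyphenyl)prop-2-enoate
Product: 9 (2R,3R,4S)-2-[4-(tert-butyldimethylsilyloxy)phenyl]-4-[(E)-3-methoxy-1-(4-methoxyphenyl)-3-oxoprop-1-en-1-yl]tetrahydrofuran-3-carbaldehyde, via oxocarbenium silyl enol ether ion pair 8 (not isolated)
Conditions: Me3SiOTf (0.1 equiv), CH2Cl2, −78 → −20 °C; then Et3N
Reagents that add atoms: none
Why: Me3SiOTf silylates the enol-ether oxygen of the acetal, the C2–O bond to that oxygen ionises, and ion pair 8 (an aryl-stabilised oxocarbenium on the C5 oxygen, tethered through C5–C4 to the (Z)-silyl enol ether C3=C9) recombines through carbon, after which silyl transfer frees the aldehyde and the catalyst. The closest known reaction type is the Lewis-acid-mediated vinyl acetal (Petasis–Ferrier-type) rearrangement of 4,5-dihydro-1,3-dioxepines to tetrahydrofuran-3-carbaldehydes, an O-to-C 1,3-shift that contracts the seven-membered ring by two atoms (the enol oxygen and C9 leave the ring). The only ring closed is the tetrahydrofuran, by C3–C2 bond formation in a formally 5-(enolexo)-endo-trig aldol-type attack on the oxocarbenium carbon. C4, set in step 3 and untouched here, is the controlling element: closure is reversible (retro-aldol back to 8) and C3 is enolisable, so the product should settle into the all-trans arrangement in which the aryl group and the C4 side chain are cis-1,3 and the formyl group is trans to both, which is (2R,3R) beside (4S). The step needs ionisation at the enol-ether oxygen only and attack by C3 only; the first is secured because only that oxygen can leave as a silyl enol ether, the second because the one other alkene is an electron-poor acrylate and the aryl silyl ether is inert to catalytic Me3SiOTf. Both acetal epimers of 7 converge because that carbon is planar in 8.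

Step 5
Reactants: 9 (2R,3R,4S)-2-[4-(tert-butyldimethylsilyloxy)phenyl]-4-[(E)-3-methoxy-1-(4-methoxyphenyl)-3-oxoprop-1-en-1-yl]tetrahydrofuran-3-carbaldehyde
Product: 11 (2R,3R,4R)-2-[4-(tert-butyldimethylsilyloxy)phenyl]-4-(4-methoxybenzoyl)tetrahydrofuran-3-carbaldehyde, via secondary ozonide 10 (not isolated)
Conditions: O3, CH2Cl2, −78 °C (stopped at first excess); then PPh3, −78 °C → rt
Reagents that add atoms: ozone, [O-][O+]=O
Why: Ozonolysis with reductive work-up should cleave the only C=C bond and unmask the aryl ketone while the arenes and the aldehyde survive at −78 °C; no stereocentre is formed, and C3 and C4, now both next to carbonyl groups, stay in the thermodynamically preferred trans arrangement.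

Step 6
Reactants: 11 (2R,3R,4R)-2-[4-(tert-butyldimethylsilyloxy)phenyl]-4-(4-methoxybenzoyl)tetrahydrofuran-3-carbaldehyde
Product: 13 [(2R,3S,4R)-2-[4-(tert-butyldimethylsilyloxy)phenyl]-4-[(S)-hydroxy(4-methoxyphenyl)methyl]tetrahydrofuran-3-yl]methanol, via lithium keto alkoxide 12 (not isolated)
Conditions: LiBH(sBu)3 (2.5 equiv), THF, −78 → −20 °C; then H2O
Reagents that add atoms: none
Why: The bulky hydride should reduce the aldehyde first and then the aryl ketone by Felkin–Anh addition anti to C3, the more substituted α-branch of C4, which gives the (S)-carbinol at C7' (substrate-controlled carbonyl reduction).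

Step 7
Reactants: 13 [(2R,3S,4R)-2-[4-(tert-butyldimethylsilyloxy)phenyl]-4-[(S)-hydroxy(4-methoxyphenyl)methyl]tetrahydrofuran-3-yl]methanol
Product: 14 [(2R,3S,4R)-4-[(S)-acetoxy(4-methoxyphenyl)methyl]-2-[4-(tert-butyldimethylsilyloxy)phenyl]tetrahydrofuran-3-yl]methyl acetate
Conditions: Ac2O, pyridine, 4-(dimethylamino)pyridine (cat.), CH2Cl2, 0 °C → rt
Reagents that add atoms: acetic anhydride, CC(=O)OC(C)=O
Why: Nucleophile-catalysed acylation should esterify the primary and the secondary benzylic hydroxyl under basic, non-ionising conditions, so no stereocentre is touched.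

Step 8
Reactants: 14 [(2R,3S,4R)-4-[(S)-acetoxy(4-methoxyphenyl)methyl]-2-[4-(tert-butyldimethylsilyloxy)phenyl]tetrahydrofuran-3-yl]methyl acetate
Product: 15 [(2R,3S,4R)-4-[(S)-acetoxy(4-methoxyphenyl)methyl]-2-(4-hydroxyphenyl)tetrahydrofuran-3-yl]methyl acetate
Conditions: Bu4NF, AcOH (1:1, 1.2 equiv), THF, 0 °C
Reagents that add atoms: none
Why: Buffered fluoride should cleave the aryl silyl ether (desilylation) much faster than it touches the two alkyl acetates, and the buffer suppresses phenoxide-driven opening of the benzylic ether, so all four stereocentres are kept.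

**Compound list**

1 | (Z)-but-2-ene-1,4-diol | OC/C=C\CO | starting material
2 | 4-(tert-butyldimethylsilyloxy)benzaldehyde | O=Cc1ccc(O[Si](C)(C)C(C)(C)C)cc1 | starting material
3 | 2-[4-(tert-butyldimethylsilyloxy)phenyl]-4,7-dihydro-1,3-dioxepine | CC(C)(C)[Si](C)(C)Oc1ccc(C2OCC=CCO2)cc1 | intermediate
4 | methyl 3-(4-methoxyphenyl)-3-oxopropanoate | COC(=O)CC(=O)c1ccc(OC)cc1 | starting material
5 | sodium (Z)-enolate of 4 | [Na+].COC(=O)/C=C(\[O-])c1ccc(OC)cc1 | intermediate
6 | methyl (Z)-3-(4-methoxyphenyl)-3-(trifluoromethanesulfonyloxy)prop-2-enoate | COC(=O)/C=C(\OS(=O)(=O)C(F)(F)F)c1ccc(OC)cc1 | intermediate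
7 | methyl (E)-3-[(5S)-2-[4-(tert-butyldimethylsilyloxy)phenyl]-4,5-dihydro-1,3-dioxepin-5-yl]-3-(4-methoxyphenyl)prop-2-enoate, both epimers at the acetal carbon | COC(=O)/C=C(\[C@H]1COC(c2ccc(O[Si](C)(C)C(C)(C)C)cc2)OC=C1)c1ccc(OC)cc1 | intermediate
8 | ion pair: (S)-configured oxocarbenium with pendant (Z)-trimethylsilyl enol ether, triflate counter-ion | COC(=O)/C=C(\[C@@H](C[O+]=Cc1ccc(O[Si](C)(C)C(C)(C)C)cc1)/C=C\O[Si](C)(C)C)c1ccc(OC)cc1.[O-]S(=O)(=O)C(F)(F)F | intermediate
9 | (2R,3R,4S)-2-[4-(tert-butyldimethylsilyloxy)phenyl]-4-[(E)-3-methoxy-1-(4-methoxyphenyl)-3-oxoprop-1-en-1-yl]tetrahydrofuran-3-carbaldehyde (all-trans) | COC(=O)/C=C(\[C@H]1CO[C@@H](c2ccc(O[Si](C)(C)C(C)(C)C)cc2)[C@@H]1C=O)c1ccc(OC)cc1 | intermediate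
10 | secondary ozonide (1,2,4-trioxolane) of 9, mixture at the two trioxolane carbons | COC(=O)C1OOC(O1)(c2ccc(OC)cc2)[C@H]3CO[C@@H](c4ccc(O[Si](C)(C)C(C)(C)C)cc4)[C@@H]3C=O | intermediate
11 | (2R,3R,4R)-2-[4-(tert-butyldimethylsilyloxy)phenyl]-4-(4-methoxybenzoyl)tetrahydrofuran-3-carbaldehyde | COc1ccc(C(=O)[C@H]2CO[C@@H](c3ccc(O[Si](C)(C)C(C)(C)C)cc3)[C@@H]2C=O)cc1 | intermediate
12 | lithium [(2R,3S,4R)-2-[4-(tert-butyldimethylsilyloxy)phenyl]-4-(4-methoxybenzoyl)tetrahydrofuran-3-yl]methanolate | [Li+].COc1ccc(C(=O)[C@H]2CO[C@@H](c3ccc(O[Si](C)(C)C(C)(C)C)cc3)[C@@H]2C[O-])cc1 | intermediate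
13 | [(2R,3S,4R)-2-[4-(tert-butyldimethylsilyloxy)phenyl]-4-[(S)-hydroxy(4-methoxyphenyl)methyl]tetrahydrofuran-3-yl]methanol | COc1ccc([C@@H](O)[C@H]2CO[C@@H](c3ccc(O[Si](C)(C)C(C)(C)C)cc3)[C@@H]2CO)cc1 | intermediate
14 | [(2R,3S,4R)-4-[(S)-acetoxy(4-methoxyphenyl)methyl]-2-[4-(tert-butyldimethylsilyloxy)phenyl]tetrahydrofuran-3-yl]methyl acetate | COc1ccc([C@@H](OC(C)=O)[C@H]2CO[C@@H](c3ccc(O[Si](C)(C)C(C)(C)C)cc3)[C@@H]2COC(C)=O)cc1 | intermediate
15 | [(2R,3S,4R)-4-[(S)-acetoxy(4-methoxyphenyl)methyl]-2-(4-hydroxyphenyl)tetrahydrofuran-3-yl]methyl acetate | COc1ccc([C@@H](OC(C)=O)[C@H]2CO[C@@H](c3ccc(O)cc3)[C@@H]2COC(C)=O)cc1 | target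

**Step count**

Total: 8 steps. Longest linear sequence: 7 steps (steps 1, 3, 4, 5, 6, 7, 8).

**Steps most likely to fail, with fallbacks**

Step 3 (Heck reaction). The hindered, ester-bearing alkenylpalladium species may insert slowly into the unactivated ring alkene. Palladium hydride re-addition could then move the enol-ether double bond into conjugation with the acrylate and erase C5, the triflate could decay under amine and heat, or enantioface selection could be weak. The fallback is an oxidative boron-Heck coupling, which is base-free, runs at room temperature and uses a nitrogen ligand. It sets out from 6. Miyaura borylation (B2pin2, PdCl2(dppf), KOAc, dioxane, 80 °C) should convert 6 with retention into methyl (E)-3-(4-methoxyphenyl)-3-(4,4,5,5-tetramethyl-1,3,2-dioxaborolan-2-yl)prop-2-enoate F1. F1 and 3 are then coupled under divalent palladium catalysis (Pd(OAc)2, 4-tert-butyl-2-(pyridin-2-yl)-4,5-dihydrooxazole, O2 at 1 atm, DMF, rt; ligand enantiomer chosen for the (5S) product), with transmetalation in place of oxidative addition. The fallback comes back to the route at 7.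

Step 4 (ring contraction). The ion pair may collapse with the aryl group trans to the C4 side chain and not be corrected, because the retro-aldol is slow at temperatures the substrate tolerates. The oxocarbenium partner may also be lost by adventitious hydrolysis. The fallback is a classical aldol and acid-mediated cycloetherification without vinyl acetal chemistry, and it sets out from 7.
- AcOH–H2O–THF at rt should hydrolyse the vinyl acetal to the lactol methyl (E)-3-[(3S)-5-hydroxytetrahydrofuran-3-yl]-3-(4-methoxyphenyl)prop-2-enoate F2, with 2 recovered.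
- TEMPO (cat.) and PhI(OAc)2 in CH2Cl2 should oxidise F2 to the lactone methyl (E)-3-(4-methoxyphenyl)-3-[(3S)-5-oxotetrahydrofuran-3-yl]prop-2-enoate F3.
- LiN(iPr)2 in THF at −78 °C, then 2, should give the trans aldol adduct methyl (E)-3-[(3S,4S)-4-{[4-(tert-butyldimethylsilyloxy)phenyl](hydroxy)methyl}-5-oxotetrahydrofuran-3-yl]-3-(4-methoxyphenyl)prop-2-enoate F4.
- Disiamylborane, (Me2CHCHMe)2BH, in THF at 0 °C should reduce only the lactone, to the lactol methyl (E)-3-[(3S,4S)-4-{[4-(tert-butyldimethylsilyloxy)phenyl](hydroxy)methyl}-5-hydroxytetrahydrofuran-3-yl]-3-(4-methoxyphenyl)prop-2-enoate F5.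
- Camphorsulfonic acid (cat.) in CH2Cl2 at rt should then ionise the benzylic alcohol, and the C5 hydroxyl of the open hydroxy aldehyde captures the cation. The enolisable C3 and the reversible benzylic C–O bond should let the all-trans aldehyde accumulate.

The fallback comes back to the route at 9.

Step 6 (double reduction). Facial selectivity at the ketone may be eroded: the lithium alkoxide formed at C9 can chelate the ketone and override the Felkin–Anh preference, and C4 may epimerise under the basic hydride before reduction. The fallback uses two stages with reagent control and sets out from 11. NaBH4 (0.3 equiv) in CH2Cl2–MeOH at −78 °C should reduce the aldehyde only, to [(2R,3S,4R)-2-[4-(tert-butyldimethylsilyloxy)phenyl]-3-(hydroxymethyl)tetrahydrofuran-4-yl](4-methoxyphenyl)methanone F6. Corey–Bakshi–Shibata reduction (2-methyl-CBS-oxazaborolidine, BH3·SMe2, THF, −20 °C; the catalyst enantiomer that gives the (S)-carbinol with the aryl group as the large substituent) then reduces the aryl ketone under catalyst control. The fallback comes back to the route at 13.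

**Further compounds**

F1 | step 3 | methyl (E)-3-(4-methoxyphenyl)-3-(4,4,5,5-tetramethyl-1,3,2-dioxaborolan-2-yl)prop-2-enoate | COC(=O)/C=C(\B1OC(C)(C)C(C)(C)O1)c1ccc(OC)cc1
F2 | step 4 | methyl (E)-3-[(3S)-5-hydroxytetrahydrofuran-3-yl]-3-(4-methoxyphenyl)prop-2-enoate (lactol, both anomers) | COC(=O)/C=C(\[C@H]1COC(O)C1)c1ccc(OC)cc1
F3 | step 4 | methyl (E)-3-(4-methoxyphenyl)-3-[(3S)-5-oxotetrahydrofuran-3-yl]prop-2-enoate | COC(=O)/C=C(\[C@H]1COC(=O)C1)c1ccc(OC)cc1
F4 | step 4 | methyl (E)-3-[(3S,4S)-4-{[4-(tert-butyldimethylsilyloxy)phenyl](hydroxy)methyl}-5-oxotetrahydrofuran-3-yl]-3-(4-methoxyphenyl)prop-2-enoate (carbinol epimers) | COC(=O)/C=C(\[C@H]1COC(=O)[C@@H]1C(O)c1ccc(O[Si](C)(C)C(C)(C)C)cc1)c1ccc(OC)cc1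
F5 | step 4 | methyl (E)-3-[(3S,4S)-4-{[4-(tert-butyldimethylsilyloxy)phenyl](hydroxy)methyl}-5-hydroxytetrahydrofuran-3-yl]-3-(4-methoxyphenyl)prop-2-enoate (lactol, carbinol epimers) | COC(=O)/C=C(\[C@H]1COC(O)[C@@H]1C(O)c1ccc(O[Si](C)(C)C(C)(C)C)cc1)c1ccc(OC)cc1
F6 | step 6 | [(2R,3S,4R)-2-[4-(tert-butyldimethylsilyloxy)phenyl]-3-(hydroxymethyl)tetrahydrofuran-4-yl](4-methoxyphenyl)methanone | COc1ccc(C(=O)[C@H]2CO[C@@H](c3ccc(O[Si](C)(C)C(C)(C)C)cc3)[C@@H]2CO)cc1
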